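**Assumption:** the target is read as 18-acetoxy-8α-hydroxylabd-13(E)-en-15-oic acid, normal labdane series (4R,5R,8R,9R,10S; CH2OAc equatorial on C4). Labdane ring numbering is used throughout; abietane C14 is the carbon that ends as C17.

## Retrosynthetic overview

1. 18 ⇐ 16 ⇐ 15: acetylation of the primary C18–OH and ester hydrolysis come last.
2. 15 ⇐ 13 + 14: the C12–C13 bond and the 13(E) alkene come from a visible-light nickel/photoredox decarboxylative syn-hydroalkylation of methyl but-2-ynoate (key step, new).
3. 13 ⇐ 11 ⇐ 9: autoxidative excision of the isopropyl unit; the C8 carbinol comes from hydrogen-atom-transfer hydration of an exocyclic alkene under substrate control.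
4. 9 ⇐ 5 ⇐ 3: reductive 1,3-transposition of an enal made by oxidative cleavage of the C13=C14 bond of abietinol (ring C is opened).
5. 3 ⇐ 1: rings A and B, with C4, C5, C9, C10 and the C18 oxygen, are bought as (−)-abietic acid; no ring is formed, only ring C is cut.

## Route

**Step 1**
Reactants: 1 (−)-abietic acid
Product: 3 abietinol (abieta-7,13-dien-18-ol), via abieta-7,13-dien-18-al 2 (not isolated)
Conditions: LiAlH4 (1.5 equiv), THF, 0 °C to reflux; then Na2SO4·10H2O
Reagents that add atoms: none
Why: LiAlH4 reduction of the C18 carboxylic acid runs through the aldehyde to the primary alcohol and leaves the diene and the bought C4, C5, C9 and C10 stereocentres untouched.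

**Step 2**
Reactants: 3 abietinol
Product: 5 18-hydroxy-13-oxo-13,14-seco-abiet-7-en-14-al, via abiet-7-ene-13α,14α,18-triol 4 (not isolated)
Conditions: OsO4 (2 mol %), NaIO4 (3 equiv), 2,6-lutidine (2 equiv), 1,4-dioxane–H2O 3:1, 20 °C
Reagents that add atoms: osmium tetroxide OsO4, O=[Os](=O)(=O)=O; sodium periodate NaIO4, [Na+].[O-]I(=O)(=O)=O
Why: Lemieux–Johnson oxidative cleavage: osmylation occurs at the distal, less hindered C13=C14 bond (the usual site of OsO4 and KMnO4 attack on abietates), periodate cleaves the glycol, and the surviving C7=C8 bond is then an electron-poor enal that resists further osmylation.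

**Step 3**
Reactants: 5 18-hydroxy-13-oxo-13,14-seco-abiet-7-en-14-al
Product: 6 14-(E)-N-tosylhydrazone of 5
Conditions: TsNHNH2 (1.05 equiv), MeOH, 0 to 20 °C
Reagents that add atoms: p-toluenesulfonyl hydrazide, Cc1ccc(cc1)S(=O)(=O)NN
Why: Hydrazone condensation is chemoselective for the aldehyde because the α-branched isopropyl ketone condenses far more slowly.

**Step 4**
Reactants: 6 14-(E)-N-tosylhydrazone of 5
Product: 9 18-hydroxy-13,14-seco-abiet-8(14)-en-13-one, via N-boryl tosylhydrazine 7 (not isolated), via allylic diazene 8 (not isolated)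
Conditions: catecholborane (3 equiv), CHCl3, −10 to 0 °C; then NaOAc·3H2O (3 equiv), reflux
Reagents that add atoms: none
Why: Kabalka reductive alkene transposition: hydride adds to C=N, acetate-triggered loss of sulfinate gives the allylic diazene, and its retro-ene loss of N2 delivers H to C7 and moves the alkene to the exocyclic C8 methylene position, the tosylhydrazone being reduced much faster than the hindered ketone.

**Step 5**
Reactants: 9 18-hydroxy-13,14-seco-abiet-8(14)-en-13-one
Product: 11 8α,18-dihydroxy-13,14-seco-abietan-13-one, via 8α-hydroperoxide 10 (not isolated)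
Conditions: Co(acac)2 (20 mol %), PhSiH3 (2.5 equiv), O2 (1 atm), THF–i-PrOH, 0 to 20 °C; then PPh3 (1.2 equiv)
Reagents that add atoms: dioxygen, O=O
Why: Mukaiyama hydration (cobalt-hydride hydrogen-atom transfer): H is delivered to the methylene carbon and the planar tertiary C8 radical is trapped by O2 mainly on the α face because the axial β trajectory is blocked by the syn-axial 10β-methyl group, which sets C8 (8α-OH, 8β-CH3) under control of the bought C9 and C10 centres, the hydroperoxide then being reduced by PPh3.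

**Step 6**
Reactants: 11 8α,18-dihydroxy-13,14-seco-abietan-13-one
Product: 13 8α,18-dihydroxy-14,15,16-trinorlabdan-13-oic acid, via 15-hydroperoxy ketone 12 (not isolated)
Conditions: KOtBu (5 equiv), O2 (1 atm), t-BuOH–DME 1:1, 20 °C; then 1 M HCl, 0 °C, to pH 4
Reagents that add atoms: dioxygen, O=O
Why: Base-mediated autoxidative ketone cleavage (Doering–Haines type): the more substituted enolate is oxygenated at the tertiary α-carbon C15 and the α-hydroperoxy ketone fragments through a dioxetane alkoxide to the C13 carboxylate and acetone without touching any stereocentre.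

**Step 7**
Reactants: 13 8α,18-dihydroxy-14,15,16-trinorlabdan-13-oic acid; 14 methyl but-2-ynoate
Product: 15 methyl 8α,18-dihydroxylabd-13(E)-en-15-oate
Conditions: 4CzIPN (2 mol %), NiCl2(dme) (10 mol %), dtbbpy (12 mol %), Cs2CO3 (0.2 equiv), 14 (2.5 equiv), degassed DMSO, 450 nm LEDs, 25 °C
Reagents that add atoms: none
Why: Proposed new method: a visible-light decarboxylative syn-hydroalkylation of a 2-alkynoate by a free primary alkanoic acid under nickel/organic-photocatalyst dual catalysis, reasoning that excited 4CzIPN oxidises the carboxylate of 13, CO2 loss gives the primary C12 radical, low-valent nickel captures it, the alkyl–nickel bond adds syn across the polarised alkyne with carbon bonding to the β-carbon, and protodemetalation by the substrate acid with retention leaves C12 and the new vinylic H cis (C12 trans to CO2Me, hence 13E) while the free hydroxyls are spectators; the closest known reaction type is the photoredox/nickel decarboxylative hydroalkylation of simple alkynes, which to my knowledge has not been shown for an unprotected hydroxy acid or for a 2-alkynoate giving a trisubstituted 3-methyl-2-enoate.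

**Step 8**
Reactants: 15 methyl 8α,18-dihydroxylabd-13(E)-en-15-oate
Product: 16 8α,18-dihydroxylabd-13(E)-en-15-oic acid
Conditions: LiOH·H2O (5 equiv), THF–MeOH–H2O 3:1:1, 45 °C; then 1 M HCl to pH 3–4
Reagents that add atoms: lithium hydroxide LiOH, [Li+].[OH-]
Why: Saponification of the methyl ester; the trisubstituted (E)-enoate does not isomerise and no other base-labile group is present.

**Step 9**
Reactants: 16 8α,18-dihydroxylabd-13(E)-en-15-oic acid
Product: 18 18-acetoxy-8α-hydroxylabd-13(E)-en-15-oic acid (target), via mixed acetic anhydride 17 (not isolated)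
Conditions: Ac2O (4 equiv), pyridine, 20 °C; then H2O, 20 °C, 1 h
Reagents that add atoms: acetic anhydride, CC(=O)OC(C)=O
Why: Pyridine-mediated O-acetylation takes only the primary C18 hydroxyl (the tertiary 8α-hydroxyl is inert without DMAP), and the mixed anhydride formed at C15 is hydrolysed back to the acid by the aqueous pyridine work-up.

## Compound list

1 | (−)-abietic acid, abieta-7,13-dien-18-oic acid (4α-CO2H, 4β-CH3, 5α-H, 9α-H, 10β-CH3) | OC(=O)[C@]1(C)CCC[C@]2(C)[C@@H](CCC(C(C)C)=C3)C3=CC[C@@H]12 | starting material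
2 | abieta-7,13-dien-18-al (ring stereochemistry as in 1) | O=C[C@]1(C)CCC[C@]2(C)[C@@H](CCC(C(C)C)=C3)C3=CC[C@@H]12 | intermediate
3 | abietinol, abieta-7,13-dien-18-ol | OC[C@]1(C)CCC[C@]2(C)[C@@H](CCC(C(C)C)=C3)C3=CC[C@@H]12 | intermediate
4 | abiet-7-ene-13α,14α,18-triol (cis-glycol, drawn α,α; the face of osmylation is immaterial) | OC[C@]1(C)CCC[C@]2(C)[C@@H](CC[C@@]3(O)C(C)C)C(=CC[C@@H]12)[C@H]3O | intermediate
5 | 18-hydroxy-13-oxo-13,14-seco-abiet-7-en-14-al (formyl on C8 of the C7=C8 alkene; 4-methyl-3-oxopentyl chain on C9, 9α-H) | OC[C@]1(C)CCC[C@]2(C)[C@@H](CCC(=O)C(C)C)C(C=O)=CC[C@@H]12 | intermediate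
6 | 14-(E)-N-tosylhydrazone of 5 | OC[C@]1(C)CCC[C@]2(C)[C@@H](CCC(=O)C(C)C)C(/C=N/NS(=O)(=O)c3ccc(C)cc3)=CC[C@@H]12 | intermediate
7 | N-(catecholboryl)-N′-tosyl allylic hydrazine from 6 | OC[C@]1(C)CCC[C@]2(C)[C@@H](CCC(=O)C(C)C)C(CN(NS(=O)(=O)c3ccc(C)cc3)B3Oc4ccccc4O3)=CC[C@@H]12 | intermediate
8 | allylic diazene (C14–N=NH on C8 of the C7=C8 alkene) | OC[C@]1(C)CCC[C@]2(C)[C@@H](CCC(=O)C(C)C)C(CN=N)=CC[C@@H]12 | intermediate
9 | 18-hydroxy-13,14-seco-abiet-8(14)-en-13-one (exocyclic methylene on C8, 9α-H) | OC[C@]1(C)CCC[C@]2(C)[C@@H](CCC(=O)C(C)C)C(=C)CC[C@@H]12 | intermediate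
10 | 8α-hydroperoxy-18-hydroxy-13,14-seco-abietan-13-one | OC[C@]1(C)CCC[C@]2(C)[C@@H](CCC(=O)C(C)C)[C@](C)(OO)CC[C@@H]12 | intermediate
11 | 8α,18-dihydroxy-13,14-seco-abietan-13-one (8α-OH equatorial, 8β-CH3 axial) | OC[C@]1(C)CCC[C@]2(C)[C@@H](CCC(=O)C(C)C)[C@](C)(O)CC[C@@H]12 | intermediate
12 | 15-hydroperoxy-8α,18-dihydroxy-13,14-seco-abietan-13-one | OC[C@]1(C)CCC[C@]2(C)[C@@H](CCC(=O)C(C)(C)OO)[C@](C)(O)CC[C@@H]12 | intermediate
13 | 8α,18-dihydroxy-14,15,16-trinorlabdan-13-oic acid | OC[C@]1(C)CCC[C@]2(C)[C@@H](CCC(=O)O)[C@](C)(O)CC[C@@H]12 | intermediate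
14 | methyl but-2-ynoate | CC#CC(=O)OC | starting material
15 | methyl 8α,18-dihydroxylabd-13(E)-en-15-oate | OC[C@]1(C)CCC[C@]2(C)[C@@H](CC/C(C)=C/C(=O)OC)[C@](C)(O)CC[C@@H]12 | intermediate
16 | 8α,18-dihydroxylabd-13(E)-en-15-oic acid | OC[C@]1(C)CCC[C@]2(C)[C@@H](CC/C(C)=C/C(=O)O)[C@](C)(O)CC[C@@H]12 | intermediate
17 | acetic 18-acetoxy-8α-hydroxylabd-13(E)-en-15-oic anhydride | CC(=O)OC[C@]1(C)CCC[C@]2(C)[C@@H](CC/C(C)=C/C(=O)OC(C)=O)[C@](C)(O)CC[C@@H]12 | intermediate
18 | 18-acetoxy-8α-hydroxylabd-13(E)-en-15-oic acid (CNP0077667.1) | CC(=O)OC[C@]1(C)CCC[C@]2(C)[C@@H](CC/C(C)=C/C(=O)O)[C@](C)(O)CC[C@@H]12 | target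

## Step count and risks

Total step count: 9. Longest linear sequence: 9 steps (1 to 18; 14 is purchased).

The three steps most likely to fail:

**Step 7 (the new step).** Unactivated primary acids are poor partners in direct photoredox/nickel decarboxylative couplings, and an uncatalysed radical addition to the ynoate would erode the E:Z ratio. The fallback uses known chemistry, sets out from 13 and comes back at 15. MeLi (5 equiv, THF, 0 °C) converts the carboxylic acid into the methyl ketone 8α,18-dihydroxy-14,15-dinorlabdan-13-one F3. Horner–Wadsworth–Emmons olefination with trimethyl phosphonoacetate and NaH (THF, 50 °C; E:Z about 5:1, the Z ester removed by chromatography) then gives 15.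

**Step 5.** Oxygen capture by the C8 radical is fast and its facial selectivity may be modest, so the 8-epimer could form in quantity. The fallback sets out from 9 and comes back at 11, replacing radical hydration by ionic Markovnikov hydration. Oxymercuration with Hg(OAc)2 in THF–H2O at 20 °C gives 14-(acetoxymercurio)-8α,18-dihydroxy-13,14-seco-abietan-13-one F1. The mercurinium ion is opened at C8 from the α side, as expected for oxymercuration of labd-8(17)-enes. Radical demercuration with Bu3SnH (toluene, 20 °C), which does not reduce the ketone, then gives 11.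

**Step 6.** Some oxygenation at C12 would give the chain-shortened acid, and the δ-hydroxy acid can close to its lactone if acidified too strongly. The fallback sets out from 11 and comes back at 13. Baeyer–Villiger oxidation with mCPBA and NaHCO3 (CH2Cl2, 20 °C; the secondary isopropyl group migrates) gives isopropyl 8α,18-dihydroxy-14,15,16-trinorlabdan-13-oate F2. Saponification with LiOH (THF–H2O, 40 °C) and careful acidification to pH 4 then gives 13.

Further compounds
F1 | step 5 | 14-(acetoxymercurio)-8α,18-dihydroxy-13,14-seco-abietan-13-one | OC[C@]1(C)CCC[C@]2(C)[C@@H](CCC(=O)C(C)C)[C@](C[Hg]OC(C)=O)(O)CC[C@@H]12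
F2 | step 6 | isopropyl 8α,18-dihydroxy-14,15,16-trinorlabdan-13-oate | OC[C@]1(C)CCC[C@]2(C)[C@@H](CCC(=O)OC(C)C)[C@](C)(O)CC[C@@H]12
F3 | step 7 | 8α,18-dihydroxy-14,15-dinorlabdan-13-one | OC[C@]1(C)CCC[C@]2(C)[C@@H](CCC(C)=O)[C@](C)(O)CC[C@@H]12
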